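Tautomerising the C3 enol of ring C (C2=C3–OH beside C4=O) uncovers a 3,4-diketone, one oxidation level above an alpha-hydroxy ketone, so the bond between the oxygenated carbons C3 and C4 is disconnected as an acyloin. Forward, a thiazol-2-ylidene reverses the polarity of the ring A aldehyde (future C4) and joins it to a side-chain aldehyde (future C3): one operation forms C3–C4, closes six-membered ring C and sets C3. The precursor is a racemic dialdehyde, a tetramethoxysalicylaldehyde whose phenol oxygen (O1) bears the CH(4-methoxyphenyl)CHO unit (C2, C3). It is reached by etherification, full reduction and double oxidation; dehydrogenation of the cyclised acyloin then aromatises ring C.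

Key step: step 6

Assumption: the target has no stereocentre, so every chiral intermediate is carried as a racemate and its SMILES shows one enantiomer only; flavone numbering (O1, C2, C3, C4, rings A, B, C) is used for the future ring atoms throughout.

Step 1
Reactants: 1 1,2,3,4-tetramethoxybenzene
Product: 4 2,3,4,5-tetramethoxyphenol, via aryllithium 2 (not isolated), via dimethyl arylboronate 3 (not isolated)
Conditions: n-BuLi, TMEDA, THF, 0 °C to rt; B(OMe)3, −78 °C to rt; AcOH, 30% aq. H2O2, 0 °C to rt
Reagents that add atoms: hydrogen peroxide, OO (phenol oxygen of 4); n-butyllithium, [Li]CCCC (lithium of 2 only); trimethyl borate, COB(OC)OC (boron unit of 3 only)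
Why: Directed ortho-metalation, borylation and peroxide oxidation: the two free ring positions of 1 are equivalent and each lies ortho to a methoxy group, so a single aryllithium should form, and the 1,2-shift of the aryl group from boron to oxygen places the phenol at that carbon.

Step 2
Reactants: 4 2,3,4,5-tetramethoxyphenol
Product: 6 2-hydroxy-3,4,5,6-tetramethoxybenzaldehyde, via salicyl alcohol 5 (not isolated)
Conditions: MgCl2, Et3N, (CH2O)n, MeCN, reflux, N2
Reagents that add atoms: paraformaldehyde (reacts as formaldehyde), C=O
Why: Casnati–Skattebøl ortho-formylation: the magnesium phenoxide guides formaldehyde to the only free ring carbon, which is ortho to the phenol, and alcohol 5 is oxidised in the flask by Oppenauer-type hydride transfer to a second formaldehyde, conditions that leave aryl methyl ethers untouched.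

Step 3
Reactants: 6 2-hydroxy-3,4,5,6-tetramethoxybenzaldehyde; 7 methyl 2-bromo-2-(4-methoxyphenyl)acetate (racemic)
Product: 8 methyl 2-(2-formyl-3,4,5,6-tetramethoxyphenoxy)-2-(4-methoxyphenyl)acetate (racemic)
Conditions: K2CO3, DMF, rt to 50 °C
Reagents that add atoms: none
Why: Williamson ether synthesis (SN2 at an activated benzylic alpha-bromo ester), a well-known pairing of salicylaldehydes with alpha-bromoarylacetates in which carbonate deprotonates the chelated phenol but is too weak at this temperature to drive aldol closure of the product; C2 forms as a racemate, which suffices for an achiral target.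

Step 4
Reactants: 8 methyl 2-(2-formyl-3,4,5,6-tetramethoxyphenoxy)-2-(4-methoxyphenyl)acetate
Product: 9 2-[2-(hydroxymethyl)-3,4,5,6-tetramethoxyphenoxy]-2-(4-methoxyphenyl)ethan-1-ol (racemic)
Conditions: LiAlH4, THF, 0 °C
Reagents that add atoms: none
Why: Exhaustive hydride reduction takes ester and aldehyde to primary alcohols together, so the two carbonyl groups need not be differentiated and no ester reduction has to be stopped halfway, while the aryl and benzylic ethers and C2 are not affected.

Step 5
Reactants: 9 2-[2-(hydroxymethyl)-3,4,5,6-tetramethoxyphenoxy]-2-(4-methoxyphenyl)ethan-1-ol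
Product: 10 2-[1-(4-methoxyphenyl)-2-oxoethoxy]-3,4,5,6-tetramethoxybenzaldehyde (racemic)
Conditions: Dess–Martin periodinane (2.4 equiv), CH2Cl2, 0 °C to rt; crude product used the same day
Reagents that add atoms: none
Why: Dess–Martin oxidation converts both primary alcohols under base-free, nearly neutral conditions without over-oxidation, so the easily enolised alpha-aryl-alpha-aryloxy aldehyde is unveiled last and is carried on without chromatography.

Step 6
Reactants: 10 2-[1-(4-methoxyphenyl)-2-oxoethoxy]-3,4,5,6-tetramethoxybenzaldehyde
Product: 12 trans-3-hydroxy-5,6,7,8-tetramethoxy-2-(4-methoxyphenyl)chroman-4-one (racemic, 2R*,3R*), via Breslow enaminol 11 (not isolated)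
Conditions: 3,4-dimethyl-5-(2-hydroxyethyl)thiazolium iodide (20 mol %), Et3N (40 mol %), degassed CH2Cl2, slow addition of 10 to 0.01 M, Ar, rt to 35 °C
Reagents that add atoms: 3,4-dimethyl-5-(2-hydroxyethyl)thiazolium iodide, C[n+]1csc(CCO)c1C.[I-] (its carbene is bound in 11 only; no atom of it stays in 12)
Why: Proposed new method: the carbene freed from the thiazolium salt adds to the ring A aldehyde, proton transfer gives enaminol 11 in which the future C4 is nucleophilic, and this carbon attacks the side-chain aldehyde (future C3) before the catalyst leaves and unveils the C4 ketone. The closest known reaction types are the carbene-catalysed intramolecular crossed benzoin of 2-(2-oxoalkoxy)benzaldehydes, which gives 3-substituted 3-hydroxychroman-4-ones from aldehyde–ketone pairs, and intermolecular crossed benzoins in which alpha-branched, alpha-heteroatom aldehydes serve only as acceptors; an aldehyde–aldehyde closure with an alpha-aryloxy acceptor and a doubly ortho-substituted donor has not been shown. Ring C closes in the 6-exo-trig mode, the acceptor C=O lying outside the new ring. The new C3 centre is governed by C2: a chair-like transition state with the 4-methoxyphenyl group equatorial, and amine-mediated epimerisation of the acidic C3–H through the enediol, both lead to the 2,3-trans diequatorial isomer, and the outcome carries no consequence because C2 and C3 become sp2 in step 7. The selectivity required is the choice of donor: an enaminol formed at the side-chain aldehyde would hold the O1 aryloxide in the beta position and could expel it (internal redox to an aryl ester), so the aryl aldehyde must be the donor, which is favoured by the two bulky alpha substituents that slow proton transfer in the aliphatic adduct, by the inductive activation of that aldehyde as acceptor, by the benzylic acidity of the aryl adduct and by the small N-methyl carbene. Slow addition at high dilution and the proximity imposed by the ortho ether link hold bimolecular acyloin and aldol pathways in check, and the five-membered aldol of the C2 enolate onto the aryl aldehyde stays reversible with an amine base in an aprotic medium, whereas the conjugated aryl ketone is a sink.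

Step 7
Reactants: 12 trans-3-hydroxy-5,6,7,8-tetramethoxy-2-(4-methoxyphenyl)chroman-4-one
Product: 14 3-hydroxy-5,6,7,8-tetramethoxy-2-(4-methoxyphenyl)-4H-chromen-4-one (target), via flavan-3,4-dione 13 (not isolated)
Conditions: I2 (1.1 equiv), KOAc (3 equiv), AcOH, 100 °C
Reagents that add atoms: none
Why: Classical iodine–acetate dehydrogenation of dihydroflavonols: iodination of the enediol at C3 and loss of HI give dione 13, whose acidic C2–H shifts immediately to oxygen to form the aromatic 4-pyranone, while acetate buffers HI so the methyl ethers survive; copper salts under air are avoided because flavonolate complexes of divalent copper are cleaved by O2.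

Compound list
1 | 1,2,3,4-tetramethoxybenzene | COc1ccc(OC)c(OC)c1OC | starting material
2 | (2,3,4,5-tetramethoxyphenyl)lithium (not isolated) | [Li]c1cc(OC)c(OC)c(OC)c1OC | intermediate
3 | dimethyl (2,3,4,5-tetramethoxyphenyl)boronate (not isolated) | COB(OC)c1cc(OC)c(OC)c(OC)c1OC | intermediate
4 | 2,3,4,5-tetramethoxyphenol | COc1cc(O)c(OC)c(OC)c1OC | intermediate
5 | 2-(hydroxymethyl)-3,4,5,6-tetramethoxyphenol (present as its magnesium salt, not isolated) | COc1c(O)c(CO)c(OC)c(OC)c1OC | intermediate
6 | 2-hydroxy-3,4,5,6-tetramethoxybenzaldehyde | COc1c(O)c(C=O)c(OC)c(OC)c1OC | intermediate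
7 | methyl 2-bromo-2-(4-methoxyphenyl)acetate (racemic) | COC(=O)C(Br)c1ccc(OC)cc1 | starting material
8 | methyl 2-(2-formyl-3,4,5,6-tetramethoxyphenoxy)-2-(4-methoxyphenyl)acetate (racemic, S enantiomer drawn) | COc1ccc([C@@H](C(=O)OC)Oc2c(OC)c(OC)c(OC)c(OC)c2C=O)cc1 | intermediate
9 | 2-[2-(hydroxymethyl)-3,4,5,6-tetramethoxyphenoxy]-2-(4-methoxyphenyl)ethan-1-ol (racemic, S enantiomer drawn) | COc1ccc([C@@H](CO)Oc2c(OC)c(OC)c(OC)c(OC)c2CO)cc1 | intermediate
10 | 2-[1-(4-methoxyphenyl)-2-oxoethoxy]-3,4,5,6-tetramethoxybenzaldehyde (racemic, S enantiomer drawn) | COc1ccc([C@@H](C=O)Oc2c(OC)c(OC)c(OC)c(OC)c2C=O)cc1 | intermediate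
11 | 2-{2-[hydroxy(5-(2-hydroxyethyl)-3,4-dimethylthiazol-2(3H)-ylidene)methyl]-3,4,5,6-tetramethoxyphenoxy}-2-(4-methoxyphenyl)acetaldehyde (Breslow enaminol, racemic, C=C geometry undefined, not isolated) | COc1ccc([C@@H](C=O)Oc2c(OC)c(OC)c(OC)c(OC)c2C(O)=C3SC(CCO)=C(C)N3C)cc1 | intermediate
12 | trans-3-hydroxy-5,6,7,8-tetramethoxy-2-(4-methoxyphenyl)chroman-4-one (racemic, 2S,3S enantiomer drawn) | COc1ccc([C@@H]2Oc3c(OC)c(OC)c(OC)c(OC)c3C(=O)[C@H]2O)cc1 | intermediate
13 | 5,6,7,8-tetramethoxy-2-(4-methoxyphenyl)chromane-3,4-dione (racemic, S enantiomer drawn, not isolated) | COc1ccc([C@@H]2Oc3c(OC)c(OC)c(OC)c(OC)c3C(=O)C2=O)cc1 | intermediate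
14 | 3-hydroxy-5,6,7,8-tetramethoxy-2-(4-methoxyphenyl)-4H-chromen-4-one | COc1ccc(-c2oc3c(OC)c(OC)c(OC)c(OC)c3c(=O)c2O)cc1 | target

Total step count: 7
Longest linear sequence: 7 steps (1 to 14; bromo ester 7 enters in step 3)

Steps most likely to fail

Step 6 (carries the label).
- **What may go wrong:** The carbene may engage the side-chain aldehyde instead. Loss of the O1 aryloxide from that enaminol and acyl transfer would then drain the substrate irreversibly. The crowded, electron-rich aryl aldehyde may also resist enaminol formation, which leaves time for aldol chemistry of the enolisable aldehyde.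
- **Fallback:** Ring C is built by the chalcone route, which uses only known reactions, sets out from phenol 4 and returns at target 14.
- C-acetylation at the single free ring position (AcOH, BF3·OEt2, 90 °C, Friedel–Crafts/Fries type) should give 1-(2-hydroxy-3,4,5,6-tetramethoxyphenyl)ethan-1-one F1.
- Claisen–Schmidt condensation with 4-methoxybenzaldehyde (KOH, EtOH, rt) should give (E)-1-(2-hydroxy-3,4,5,6-tetramethoxyphenyl)-3-(4-methoxyphenyl)prop-2-en-1-one F2.
- Oxidative cyclisation (cat. I2, DMSO, 130 °C) should give 5,6,7,8-tetramethoxy-2-(4-methoxyphenyl)chromen-4-one F3.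
- Dimethyldioxirane in acetone/CH2Cl2 at 0 °C should give the flavone 2,3-epoxide F4, which opens with cat. p-TsOH to 14.
- Direct alkaline peroxide oxidation of F2 (Algar–Flynn–Oyamada) is not chosen, because 6'-alkoxychalcones tend to be diverted to aurones.

Step 5.
- **What may go wrong:** Hemiacetal formation between the first-formed aldehyde and the remaining alcohol, followed by over-oxidation to a seven-membered lactone. Enolisation, autoxidation or aldol closure of the dialdehyde may also occur during isolation.
- **Fallback:** A partial-reduction approach in which an alcohol and an aldehyde never coexist. It sets out from ester 8 and returns at dialdehyde 10.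
- HC(OMe)3 and cat. p-TsOH in MeOH should mask the aryl aldehyde as methyl 2-[2-(dimethoxymethyl)-3,4,5,6-tetramethoxyphenoxy]-2-(4-methoxyphenyl)acetate F5.
- i-Bu2AlH (1.1 equiv) in toluene at −78 °C should stop at the aldehyde stage, helped by the chelated alpha-aryloxy tetrahedral intermediate. This gives 2-[2-(dimethoxymethyl)-3,4,5,6-tetramethoxyphenoxy]-2-(4-methoxyphenyl)acetaldehyde F6.
- PPTS in wet acetone at rt should release the very labile electron-rich aryl acetal to give 10.

Step 3.
- **What may go wrong:** Substitution is slow at a phenoxide flanked by two ortho groups, so decomposition of the ionisable bromide and carbonate-induced aldol closure of the product gain ground.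
- **Fallback:** The order of events is inverted. It sets out from phenol 4 (with 7), bypasses step 2 and returns at 8.
- Alkylation of the less hindered, aldehyde-free phenol 4 with 7 (K2CO3, acetone, reflux) should give methyl 2-(4-methoxyphenyl)-2-(2,3,4,5-tetramethoxyphenoxy)acetate F7.
- Vilsmeier–Haack formylation (POCl3, DMF, 60 °C) should then attack the only free carbon of the pentaoxygenated ring A, which is far more nucleophilic than ring B, to give 8.

Further compounds
F1 | step 6 | 1-(2-hydroxy-3,4,5,6-tetramethoxyphenyl)ethan-1-one | CC(=O)c1c(O)c(OC)c(OC)c(OC)c1OC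
F2 | step 6 | (E)-1-(2-hydroxy-3,4,5,6-tetramethoxyphenyl)-3-(4-methoxyphenyl)prop-2-en-1-one | COc1ccc(/C=C/C(=O)c2c(O)c(OC)c(OC)c(OC)c2OC)cc1
F3 | step 6 | 5,6,7,8-tetramethoxy-2-(4-methoxyphenyl)chromen-4-one | COc1ccc(-c2cc(=O)c3c(OC)c(OC)c(OC)c(OC)c3o2)cc1
F4 | step 6 | flavone 2,3-epoxide: 2,3-epoxy-5,6,7,8-tetramethoxy-2-(4-methoxyphenyl)chroman-4-one (racemic, cis-fused, one enantiomer drawn) | COc1ccc([C@@]23Oc4c(OC)c(OC)c(OC)c(OC)c4C(=O)[C@@H]2O3)cc1
F5 | step 5 | methyl 2-[2-(dimethoxymethyl)-3,4,5,6-tetramethoxyphenoxy]-2-(4-methoxyphenyl)acetate (racemic, S enantiomer drawn) | COc1ccc([C@@H](C(=O)OC)Oc2c(OC)c(OC)c(OC)c(OC)c2C(OC)OC)cc1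
F6 | step 5 | 2-[2-(dimethoxymethyl)-3,4,5,6-tetramethoxyphenoxy]-2-(4-methoxyphenyl)acetaldehyde (racemic, S enantiomer drawn) | COc1ccc([C@@H](C=O)Oc2c(OC)c(OC)c(OC)c(OC)c2C(OC)OC)cc1
F7 | step 3 | methyl 2-(4-methoxyphenyl)-2-(2,3,4,5-tetramethoxyphenoxy)acetate (racemic, S enantiomer drawn) | COc1ccc([C@@H](C(=O)OC)Oc2cc(OC)c(OC)c(OC)c2OC)cc1
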